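## The problem

Compound 13 is a 2-aryl-3-methyl-2,3-dihydro-1,4-benzodioxine. Dioxane ring B is fused to benzene ring A through C4a and C8a, carries the 4-hydroxy-3,5-dimethoxyphenyl ring C on C2 and a methyl group on C3, and ring A bears a methoxyl at C5 and an (E)-propenyl group at C7. The two ring oxygens are not interchangeable: O1, on the benzylic carbon C2, must sit on C8a (meta to the side chain), and O4, on C3, must sit on C4a (para to the side chain, next to the C5 methoxyl). Any construction from a free catechol therefore has to choose between two very similar phenols. C2 and C3 are adjacent stereocentres, (2R,3R), with aryl and methyl trans. C3 is robust once its C–O bond exists, whereas C2 is benzylic and para-oxygenated and can be set or lost by substitution, so the sound logic is to fix C3 first and let a stereospecific event at C2 define the relative configuration. Three features are fragile: the (E)-propenyl styrene (hydrogenation, strong acid, electrophilic oxidants), the electron-rich free phenol of ring C (oxidants), and the C2–O1 bond, a para-oxygenated benzyl aryl ether (acid, hydrogenolysis). The enabling feature is that O1 and O4 sit on the adjacent carbons C8a and C4a while C4a lies para to C7. An acceptor at C7 makes a halogen at C4a a site for C–O coupling and leaves the C8a oxygen as an ordinary phenol nucleophile, and the O1–C2–C3–O4 unit is the retron of an epoxide opened by that phenol.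

## Retrosynthesis

**13 from 12.** The last cut is the acetal C–O bond of a methoxymethyl ether on the ring C phenol, leading back to 12. The protecting group has to survive hypochlorite, carbonate at 110 °C, hydride, MnO2 and an amide base, and it must leave without hydrogen, which would saturate the propenyl group and endanger the C2–O1 bond. A benzyl ether would have to be removed before the olefination and would push a free phenoxide through three steps. An aryl silyl ether is doubtful under hot carbonate in DMF. The methoxymethyl ether meets every demand and costs one mild acidic step at the end.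

**12 from 11, 10 and 9.** The C7 side chain is cut at its double bond, leading to aldehyde 11 (Julia–Kocienski ethylidenation in the forward sense). Aldehyde 11 comes from alcohol 10 and this from methyl ester 9 by redox adjustment. The propenyl group is not carried through the ring-forming step because C7 must hold an acceptor para to the C4a leaving group. The ester is preferred to the aldehyde because it is inert to alkoxide and carbonate at 110 °C.

**9 from 3 and 7.** Ring B is cut at O1–C2 and O4–C4a, giving bromophenol 3 and cis-epoxide 7. Against a catechol alkylation or an oxidative phenol–propenylphenol coupling, this cut assigns each oxygen a fixed origin: the phenol oxygen of 3 becomes O1 and the epoxide oxygen becomes O4. It also turns the relative configuration into a consequence of epoxide geometry. The precursors are two monocyclic fragments of similar size, and only 7 is chiral. The forward reaction must open 7 at its benzylic carbon with clean inversion, passing through bromo alcohol 8, and then close the ring at a bromide flanked by two oxygen substituents, which the para ester and copper catalysis should allow.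

**7 from 6, 5 and 4.** The epoxide is cut back to (Z)-olefin 6. The cis geometry is required because a single inversion at C2 must end in the trans dioxane, so an (E)-olefin route would give the wrong diastereomer. A chiral manganese salen catalyst sets both stereocentres of 7 in one step. Olefin 6 is cut at its double bond to aldehyde 5 (Z-selective Wittig ethylidenation), and 5 is the methoxymethyl ether of syringaldehyde 4.

**3 from 2 and 1.** Bromophenol 3 is cut at its methyl ether O–CH3 bond to the symmetric diphenol ester 2, the methyl ester of acid 1. In 1 the bromine already stands between the two oxygens and para to the carboxyl group, so the whole ring A regiochemistry reduces to a monomethylation of two equivalent phenols.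

## Roads not taken

**Alternative 1:** The cut runs through O4–C3 and C2–C3, so the C2–C3 bond itself is made. Rh2(OAc)4 would decompose ethyl diazoacetate A4, the phenol oxygen of 4-allyl-2-bromo-6-methoxyphenol A2 would add to the rhodium carbene, and the oxonium ylide would be trapped by 4-(tert-butyldimethylsilyloxy)-3,5-dimethoxybenzaldehyde A3 under a chiral phosphoric acid, giving adduct A1.
- Merits: three achiral components, the C2–C3 bond and both stereocentres in one catalytic step, and an allyl group that needs only a double-bond shift later.
- Weak points: the 1,2-proton shift to the plain O–H insertion product competes, and A3 is an electron-rich, hindered and therefore poor acceptor. Relative and absolute configuration both rest on the catalyst pair. The ester of A1 stands where the target has a methyl group, which costs three steps (reduction, selective activation of the primary alcohol beside the benzylic one, hydride displacement). Ring B must still be closed afterwards at a bromide without a para acceptor.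
- Comparison: in convergence and in complexity created per step this road is the better one. The chosen plan sets against it a stereochemical outcome that follows from two well-understood events (catalyst-controlled epoxidation of 6, stereospecific inversion on 7), a methyl group present from the start, and ring closure in the same operation. About five operations after A1 are matched by four simpler ones after 9.

**Alternative 2:** Only O1–C8a is cut. Pd(OAc)2, a bulky di-tert-butyl(biaryl)phosphine and Cs2CO3 would couple the benzylic hydroxyl of bromo alcohol A6 with the bromide at C8a to give benzodioxane A5, with retention at both stereocentres.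
- Merits: no substitution at a stereocentre, no regiochemical question, and an end game of two steps (allyl isomerisation, desilylation) against four.
- Weak points: A6 must already contain both stereocentres and the O4–C4a bond. A plausible preparation (etherification of a lactate ester with A2 under inversion, conversion to the aryl ketone, diastereoselective reduction) needs about six steps and a reduction whose sense must be tuned. The key step makes one bond and no stereocentre. The bromide of A6 has no para acceptor, and the aryl silyl ether and allyl group are exposed to hot carbonate.
- Comparison: the ring closure is mechanistically the safer one and the end game is shorter, so in these respects this road is at least as good. The chosen plan sets against it a key step that forms two bonds, fragment syntheses of two and three steps, and stereocentres from a single catalytic step instead of chiral pool plus a diastereoselective reduction.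

**Alternative 3:** O1–C2 is cut in the oxidative sense. Controlled-potential anodic two-electron oxidation of phenol A8 would give the para-quinone methide, which the ring A hydroxyl captures at C2 to give aldehyde A7.
- Merits: no protecting groups, a biomimetic closure, C2 set under control of the single C3 centre, and a product one olefination away from 13.
- Weak points: the capture is diastereoselective, not stereospecific, so the trans/cis outcome is open. A7 keeps an oxidisable syringyl phenol and can be over-oxidised. The quinone methide can tautomerise or be trapped by the medium. A8 needs the O4–C4a aryl ether built from a secondary carbinol and a differentiated catechol, which takes several steps.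
- Comparison: this road is better in protecting-group economy and in the steps after the key step. The chosen plan sets against it a stereospecific construction of C2 and a key-step product that is not as easily oxidised as its precursor.

Key step: step 6

Assumption: benzodioxane locants follow the target (O1, C2 aryl, C3 methyl, O4, C5 methoxyl, C7 side chain) in all intermediates; the (S,S) catalyst is chosen on the expectation that olefin 6 follows the facial preference known for cis-β-methylstyrene and indene; 5-(ethylsulfonyl)-1-phenyl-1H-tetrazole is treated as a purchased reagent.

## Route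

Step 1
Reactants: 1 4-bromo-3,5-dihydroxybenzoic acid
Product: 2 methyl 4-bromo-3,5-dihydroxybenzoate
Conditions: MeOH, H2SO4 (cat.), reflux
Reagents that add atoms: methanol, CO
Why: Fischer esterification; the phenols and the aryl bromide are inert to acidic methanol, and the solvent excess drives the equilibrium.

Step 2
Reactants: 2 methyl 4-bromo-3,5-dihydroxybenzoate
Product: 3 methyl 4-bromo-3-hydroxy-5-methoxybenzoate
Conditions: MeI (1.0 equiv), K2CO3 (1.0 equiv), DMF, 0 °C to rt
Reagents that add atoms: iodomethane, CI
Why: Williamson etherification of one of two equivalent phenols; with one equivalent each of base and MeI the mono-ether should be the main component of a statistical mixture, from which diol 2 (recycled) and the dimethyl ether separate by polarity.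

Step 3
Reactants: 4 syringaldehyde
Product: 5 3,5-dimethoxy-4-(methoxymethoxy)benzaldehyde
Conditions: MOMCl, i-Pr2NEt, CH2Cl2, 0 °C to rt
Reagents that add atoms: chloromethyl methyl ether, COCCl
Why: O-alkylation of the acidic para-formyl phenol with a reactive α-chloro ether (Williamson type); the aldehyde is untouched and the acetal is stable to every basic, oxidising and reducing step that follows.

Step 4
Reactants: 5 3,5-dimethoxy-4-(methoxymethoxy)benzaldehyde
Product: 6 1,3-dimethoxy-2-(methoxymethoxy)-5-[(1Z)-prop-1-en-1-yl]benzene
Conditions: EtPPh3Br, NaN(SiMe3)2, THF, 0 °C; then 5, −78 °C to rt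
Reagents that add atoms: ethyltriphenylphosphonium bromide, CC[P+](c1ccccc1)(c1ccccc1)c1ccccc1.[Br-]
Why: Wittig olefination with a non-stabilised ylide under lithium-free conditions, where kinetic formation of the cis-oxaphosphetane should favour the (Z)-olefin; residual (E)-isomer is removed on AgNO3-impregnated silica or left behind in step 5, where trans-olefins are poor substrates.

Step 5
Reactants: 6 1,3-dimethoxy-2-(methoxymethoxy)-5-[(1Z)-prop-1-en-1-yl]benzene
Product: 7 (2S,3R)-2-[3,5-dimethoxy-4-(methoxymethoxy)phenyl]-3-methyloxirane (cis)
Conditions: (S,S)-[N,N′-bis(3,5-di-tert-butylsalicylidene)-1,2-cyclohexanediaminato]manganese chloride, (S,S)-(salen)MnCl (5 mol %), 4-phenylpyridine N-oxide (20 mol %), aq. NaOCl buffered to pH 11.3, CH2Cl2, 0 °C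
Reagents that add atoms: sodium hypochlorite, [Na+].[O-]Cl
Why: Jacobsen–Katsuki epoxidation, for which conjugated cis-disubstituted aryl alkyl olefins are the best substrate class; the oxo-manganese species should deliver oxygen to one enantioface and set both stereocentres, the (S,S) catalyst giving the (2S,3R) epoxide by analogy with cis-β-methylstyrene and indene. The basic two-phase medium and the N-oxide additive protect the acid-labile epoxide and limit leakage to the trans-epoxide; purification is on Et3N-deactivated silica.

Step 6
Reactants: 3 methyl 4-bromo-3-hydroxy-5-methoxybenzoate; 7 (2S,3R)-2-[3,5-dimethoxy-4-(methoxymethoxy)phenyl]-3-methyloxirane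
Product: 9 methyl (2R,3R)-2-[3,5-dimethoxy-4-(methoxymethoxy)phenyl]-5-methoxy-3-methyl-2,3-dihydro-1,4-benzodioxine-7-carboxylate, via (1R,2R)-bromoaryl ether alcohol 8 (not isolated)
Conditions: Cs2CO3 (2.5 equiv), DMF, 80 °C; then CuI (10 mol %), 1,10-phenanthroline (20 mol %), 110 °C, one pot
Reagents that add atoms: none
Why: Cs2CO3 turns 3 into its caesium phenoxide, which attacks the benzylic carbon of 7 anti to the epoxide oxygen (SN2, inversion) and forms O1–C2; the released alkoxide is 8, with C2 now R and C3 unchanged. After CuI and 1,10-phenanthroline are added, the copper alkoxide of 8 undergoes Ullmann-type C–O coupling at the C–Br carbon (the future C4a), commonly formulated as oxidative addition of monovalent copper to a trivalent copper aryl alkoxide followed by reductive elimination, and forms O4–C4a. The closest known reaction type is the one-pot opening of epoxides by 2-halophenols followed by copper-catalysed intramolecular O-arylation to 2,3-dihydro-1,4-benzodioxines. Ring B closes by a formal 6-exo ipso substitution at the aryl carbon, with bromide leaving from outside the new ring. The only stereocentre changed is C2, and it is controlled by the epoxide itself: stereospecific anti opening converts the cis-epoxide into the trans-(2R,3R) dioxane while C3 keeps its oxygen and configuration. The step needs benzylic regioselectivity in the opening, which the electron-rich trioxygenated aryl group should supply by stabilising a loose SN2 transition state at a carbon no more hindered than its neighbour. It also needs the alkoxide to displace bromide and nothing else: the ester para to bromine activates that carbon, and because the ester is meta to O1 a Smiles-type aryl migration that would exchange the two oxygens has no driving force. Copper is added only after the epoxide is consumed, so that the Lewis acidic metal cannot trigger a Meinwald rearrangement of the electron-rich epoxide.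

Step 7
Reactants: 9 methyl (2R,3R)-2-[3,5-dimethoxy-4-(methoxymethoxy)phenyl]-5-methoxy-3-methyl-2,3-dihydro-1,4-benzodioxine-7-carboxylate
Product: 10 [(2R,3R)-2-[3,5-dimethoxy-4-(methoxymethoxy)phenyl]-5-methoxy-3-methyl-2,3-dihydro-1,4-benzodioxin-7-yl]methanol
Conditions: i-Bu2AlH (2.5 equiv), CH2Cl2, −78 to 0 °C; aq. potassium sodium tartrate
Reagents that add atoms: none
Why: hydride reduction of an aryl ester to the benzylic alcohol; acetal, aryl ethers and both stereocentres are inert to the aluminium hydride at low temperature.

Step 8
Reactants: 10 [(2R,3R)-2-[3,5-dimethoxy-4-(methoxymethoxy)phenyl]-5-methoxy-3-methyl-2,3-dihydro-1,4-benzodioxin-7-yl]methanol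
Product: 11 (2R,3R)-2-[3,5-dimethoxy-4-(methoxymethoxy)phenyl]-5-methoxy-3-methyl-2,3-dihydro-1,4-benzodioxine-7-carbaldehyde
Conditions: MnO2 (activated, excess), CH2Cl2, rt
Reagents that add atoms: none
Why: chemoselective heterogeneous oxidation of an electron-rich benzylic alcohol that stops at the aldehyde; with the phenol masked there is no other oxidisable site.

Step 9
Reactants: 11 (2R,3R)-2-[3,5-dimethoxy-4-(methoxymethoxy)phenyl]-5-methoxy-3-methyl-2,3-dihydro-1,4-benzodioxine-7-carbaldehyde
Product: 12 (2R,3R)-2-[3,5-dimethoxy-4-(methoxymethoxy)phenyl]-5-methoxy-3-methyl-7-[(1E)-prop-1-en-1-yl]-2,3-dihydro-1,4-benzodioxine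
Conditions: 5-(ethylsulfonyl)-1-phenyl-1H-tetrazole, KN(SiMe3)2, DME, −60 °C to rt
Reagents that add atoms: 5-(ethylsulfonyl)-1-phenyl-1H-tetrazole, CCS(=O)(=O)c1nnnn1-c1ccccc1
Why: Julia–Kocienski olefination; addition of the metalated sulfone to the non-enolisable aryl aldehyde, Smiles transfer of the tetrazole to oxygen and anti elimination of SO2 and the tetrazolate should give the conjugated (E)-propenyl arene. Neither stereocentre carries a hydrogen acidic enough for the amide base at low temperature.

Step 10
Reactants: 12 (2R,3R)-2-[3,5-dimethoxy-4-(methoxymethoxy)phenyl]-5-methoxy-3-methyl-7-[(1E)-prop-1-en-1-yl]-2,3-dihydro-1,4-benzodioxine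
Product: 13 2,6-dimethoxy-4-[(2R,3R)-5-methoxy-3-methyl-7-[(1E)-prop-1-en-1-yl]-2,3-dihydro-1,4-benzodioxin-2-yl]phenol
Conditions: HCl (2 M aq.), MeOH–THF, 0 °C to rt
Reagents that add atoms: none
Why: acid-catalysed acetal cleavage through the oxocarbenium ion, the formaldehyde unit passing to methanol; an aryl methoxymethyl ether flanked by two methoxyl groups is twisted and especially labile, so dilute acid at or below room temperature should suffice and spare the styrene and the C2–O1 bond.

## Compound list

1 | 4-bromo-3,5-dihydroxybenzoic acid | O=C(O)c1cc(O)c(Br)c(O)c1 | starting material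
2 | methyl 4-bromo-3,5-dihydroxybenzoate | COC(=O)c1cc(O)c(Br)c(O)c1 | intermediate
3 | methyl 4-bromo-3-hydroxy-5-methoxybenzoate | COC(=O)c1cc(O)c(Br)c(OC)c1 | intermediate
4 | syringaldehyde (4-hydroxy-3,5-dimethoxybenzaldehyde) | COc1cc(C=O)cc(OC)c1O | starting material
5 | 3,5-dimethoxy-4-(methoxymethoxy)benzaldehyde | COCOc1c(OC)cc(C=O)cc1OC | intermediate
6 | 1,3-dimethoxy-2-(methoxymethoxy)-5-[(1Z)-prop-1-en-1-yl]benzene | C/C=C\c1cc(OC)c(OCOC)c(OC)c1 | intermediate
7 | (2S,3R)-2-[3,5-dimethoxy-4-(methoxymethoxy)phenyl]-3-methyloxirane (cis) | C[C@H]1O[C@H]1c1cc(OC)c(OCOC)c(OC)c1 | intermediate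
8 | methyl 4-bromo-3-{[(1R,2R)-1-[3,5-dimethoxy-4-(methoxymethoxy)phenyl]-2-hydroxypropyl]oxy}-5-methoxybenzoate (formed in step 6, not isolated) | COC(=O)c1cc(OC)c(Br)c(c1)O[C@H](c1cc(OC)c(OCOC)c(OC)c1)[C@@H](C)O | intermediate
9 | methyl (2R,3R)-2-[3,5-dimethoxy-4-(methoxymethoxy)phenyl]-5-methoxy-3-methyl-2,3-dihydro-1,4-benzodioxine-7-carboxylate | COC(=O)c1cc(OC)c2c(c1)O[C@H](c1cc(OC)c(OCOC)c(OC)c1)[C@@H](C)O2 | intermediate
10 | [(2R,3R)-2-[3,5-dimethoxy-4-(methoxymethoxy)phenyl]-5-methoxy-3-methyl-2,3-dihydro-1,4-benzodioxin-7-yl]methanol | OCc1cc(OC)c2c(c1)O[C@H](c1cc(OC)c(OCOC)c(OC)c1)[C@@H](C)O2 | intermediate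
11 | (2R,3R)-2-[3,5-dimethoxy-4-(methoxymethoxy)phenyl]-5-methoxy-3-methyl-2,3-dihydro-1,4-benzodioxine-7-carbaldehyde | O=Cc1cc(OC)c2c(c1)O[C@H](c1cc(OC)c(OCOC)c(OC)c1)[C@@H](C)O2 | intermediate
12 | (2R,3R)-2-[3,5-dimethoxy-4-(methoxymethoxy)phenyl]-5-methoxy-3-methyl-7-[(1E)-prop-1-en-1-yl]-2,3-dihydro-1,4-benzodioxine | C/C=C/c1cc(OC)c2c(c1)O[C@H](c1cc(OC)c(OCOC)c(OC)c1)[C@@H](C)O2 | intermediate
13 | 2,6-dimethoxy-4-[(2R,3R)-5-methoxy-3-methyl-7-[(1E)-prop-1-en-1-yl]-2,3-dihydro-1,4-benzodioxin-2-yl]phenol | C/C=C/c1cc(OC)c2c(c1)O[C@H](c1cc(OC)c(O)c(OC)c1)[C@@H](C)O2 | target

## Step count and risks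

Total step count: 10. Longest linear sequence: 8 steps (4 to 13, steps 3 to 10); the ring A branch (1 to 3, steps 1 and 2) joins at step 6.

**Step 6 (key step).** The likeliest failures are:
- loss of regiocontrol in the opening (attack at the methyl-bearing carbon, which after closure gives the constitutional isomer with the ring oxygens exchanged);
- erosion of stereochemical fidelity by partial ionisation of the benzylic C–O bond before attack;
- thermal rearrangement of the epoxide before it is captured;
- stalling of the copper-mediated closure at the doubly ortho-substituted bromide, with reductive loss of bromine.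

The fallback separates the two events. It sets out from 3 and 7: the opening is run alone (Cs2CO3, DMF, 60–80 °C, no copper) and bromo alcohol 8 is isolated and purified, which removes any regioisomer and allows its configuration to be checked. The ring is then closed in a separate palladium-catalysed intramolecular C–O coupling of the secondary alcohol with the aryl bromide (Pd(OAc)2, a di-tert-butyl(biaryl)phosphine, Cs2CO3, toluene, 80 °C), in which zerovalent palladium inserts into the ester-activated C–Br bond and the alkoxide is delivered by reductive elimination. This returns to the route at 9 and makes no compound outside the compound list (F0).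

**Step 5.** The stepwise radical character of the manganese oxo transfer can leak into the trans-epoxide, which would be carried on to the cis-dioxane. Enantioselectivity may be insufficient, and the electron-rich epoxide may open or rearrange on contact with acid during reaction or chromatography. The fallback sets out from 6 and replaces the metal oxo transfer by a concerted Shi-type dioxirane epoxidation (KHSO5 as its triple salt with KHSO4 and K2SO4, K2CO3 buffer, a sugar-derived oxazolidinone-fused ketone of the cis-olefin series, MeCN–dimethoxymethane–water, 0 °C). This cannot scramble olefin geometry and runs at basic pH. The ketone antipode that delivers the (2S,3R) series has to be used, most probably the L-sugar-derived one. The fallback returns at 7 and makes no new compound (F0).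

**Step 4.** Z-selectivity of the ethylidenation of an aryl aldehyde may be incomplete, and the (E)-olefin is hard to separate and would feed trans-epoxide into the sequence. The fallback sets out from 5 and fixes the geometry by syn delivery of hydrogen instead of by kinetic olefination. Corey–Fuchs dibromo-olefination (CBr4, PPh3, Et3N, CH2Cl2, 0 °C) gives 5-(2,2-dibromoethenyl)-1,3-dimethoxy-2-(methoxymethoxy)benzene F1. Treatment with n-BuLi (2.1 equiv, THF, −78 °C) and trapping of the lithium acetylide with MeI gives 1,3-dimethoxy-2-(methoxymethoxy)-5-(prop-1-yn-1-yl)benzene F2. Semi-hydrogenation (H2, Pd/CaCO3 poisoned with Pb(OAc)2, quinoline, EtOAc, rt) returns to the route at 6.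

**Step 10.** Acid may add methanol to the electron-rich propenyl arene or oligomerise it, and once the para phenol is free the C2–O1 bond may ionise, with epimerisation at C2 or ring opening. The fallback sets out from 11 and removes the acetal before the styrene exists. The same dilute HCl in MeOH–THF gives (2R,3R)-2-(4-hydroxy-3,5-dimethoxyphenyl)-5-methoxy-3-methyl-2,3-dihydro-1,4-benzodioxine-7-carbaldehyde F3. F3 is then olefinated as its phenoxide with 5-(ethylsulfonyl)-1-phenyl-1H-tetrazole and an extra equivalent of KN(SiMe3)2 (DME, −60 °C to rt), which returns directly at 13.

## Further compounds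

F0 | step 6 | none | none
F0 | step 5 | none | none
F1 | step 4 | 5-(2,2-dibromoethenyl)-1,3-dimethoxy-2-(methoxymethoxy)benzene | COCOc1c(OC)cc(C=C(Br)Br)cc1OC
F2 | step 4 | 1,3-dimethoxy-2-(methoxymethoxy)-5-(prop-1-yn-1-yl)benzene | CC#Cc1cc(OC)c(OCOC)c(OC)c1
F3 | step 10 | (2R,3R)-2-(4-hydroxy-3,5-dimethoxyphenyl)-5-methoxy-3-methyl-2,3-dihydro-1,4-benzodioxine-7-carbaldehyde | O=Cc1cc(OC)c2c(c1)O[C@H](c1cc(OC)c(O)c(OC)c1)[C@@H](C)O2
A1 | alternative 1 | ethyl (2S,3R)-2-(4-allyl-2-bromo-6-methoxyphenoxy)-3-[4-(tert-butyldimethylsilyloxy)-3,5-dimethoxyphenyl]-3-hydroxypropanoate | C=CCc1cc(Br)c(O[C@H](C(=O)OCC)[C@H](O)c2cc(OC)c(O[Si](C)(C)C(C)(C)C)c(OC)c2)c(OC)c1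
A2 | alternative 1 | 4-allyl-2-bromo-6-methoxyphenol | C=CCc1cc(Br)c(O)c(OC)c1
A3 | alternative 1 | 4-(tert-butyldimethylsilyloxy)-3,5-dimethoxybenzaldehyde | COc1cc(C=O)cc(OC)c1O[Si](C)(C)C(C)(C)C
A4 | alternative 1 | ethyl diazoacetate | CCOC(=O)C=[N+]=[N-]
A5 | alternative 2 | (2R,3R)-7-allyl-2-[4-(tert-butyldimethylsilyloxy)-3,5-dimethoxyphenyl]-5-methoxy-3-methyl-2,3-dihydro-1,4-benzodioxine | C=CCc1cc(OC)c2c(c1)O[C@H](c1cc(OC)c(O[Si](C)(C)C(C)(C)C)c(OC)c1)[C@@H](C)O2
A6 | alternative 2 | (1R,2R)-2-(4-allyl-2-bromo-6-methoxyphenoxy)-1-[4-(tert-butyldimethylsilyloxy)-3,5-dimethoxyphenyl]propan-1-ol | C=CCc1cc(Br)c(O[C@H](C)[C@H](O)c2cc(OC)c(O[Si](C)(C)C(C)(C)C)c(OC)c2)c(OC)c1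
A7 | alternative 3 | (2R,3R)-2-(4-hydroxy-3,5-dimethoxyphenyl)-5-methoxy-3-methyl-2,3-dihydro-1,4-benzodioxine-7-carbaldehyde | O=Cc1cc(OC)c2c(c1)O[C@H](c1cc(OC)c(O)c(OC)c1)[C@@H](C)O2
A8 | alternative 3 | 3-hydroxy-4-{[(2R)-1-(4-hydroxy-3,5-dimethoxyphenyl)propan-2-yl]oxy}-5-methoxybenzaldehyde | O=Cc1cc(O)c(O[C@H](C)Cc2cc(OC)c(O)c(OC)c2)c(OC)c1
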